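**Retrosynthetic overview**
1. The enol-ether O–C(sp2) bond is cut last: a stereoretentive copper-catalysed coupling joins (S)-alcohol 8 and (Z)-alkenyl iodide 16, and fluoride then removes both silyl groups. No acid is used after step 6, because the enol ether and the benzylic ether (ortho to the C7 methoxy group, para to O1) are acid-labile.
2. Iodide 16 comes from hydroxyl-directed anti-arylmagnesiation of propargyl alcohol and iodinolysis, which places iodine cis to CH2O and so fixes the Z geometry.
3. Alcohol 8 comes from asymmetric hydrogenation of ketone 7, which sets the S centre.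
4. The pyran ring of 7 is the only ring made (both benzene rings are bought). It is closed at C2–C3 by a redox-neutral 1,5-hydride shift/cyclisation of the ortho-ethynyl aryl isopropyl ether 5, made from phenol 1 by O-isopropylation, iodination and Sonogashira ethynylation.
5. Enabling feature: C2 of the pyran ring is a gem-dimethyl carbon bound to O1, that is, the methine of an aryl isopropyl ether. Its hydridic C–H lies 1,5 to C4 across O1–C8a–C4a, and the C7 methoxy group is para to C4a, so a π-activated C3≡C4 alkyne takes the hydride at C4 and bonds to the resulting oxocarbenium carbon at C3.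

Key step: step 5

Remark: chromene numbering (O1, C2, C3, C4, C4a, C5 to C8, C8a) is used throughout; the target is read as S at the benzylic carbon and Z at the enol ether (ether oxygen cis to CH2OH), and 1 is taken as a bought compound.

**Route**

Step 1
Reactants: 1 1-(4-hydroxy-2-methoxyphenyl)ethanone
Product: 2 1-(2-methoxy-4-isopropoxyphenyl)ethanone
Conditions: 2-bromopropane, K2CO3, DMF, 60 °C
Reagents that add atoms: 2-bromopropane CC(C)Br
Why: Williamson etherification of the only phenol, made acidic by the para acetyl group, should proceed cleanly with an excess of the secondary bromide while the ketone is untouched.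

Step 2
Reactants: 2 1-(2-methoxy-4-isopropoxyphenyl)ethanone
Product: 3 1-(5-iodo-2-methoxy-4-isopropoxyphenyl)ethanone
Conditions: N-iodosuccinimide, CF3CO2H (cat.), MeCN, 0 °C to rt
Reagents that add atoms: N-iodosuccinimide O=C1CCC(=O)N1I
Why: Electrophilic aromatic iodination should go to C5, para to the methoxy group and ortho to the isopropoxy group, because C3 is shielded between two alkoxy groups and C6 lies ortho to the deactivating acetyl group.

Step 3
Reactants: 3 1-(5-iodo-2-methoxy-4-isopropoxyphenyl)ethanone
Product: 4 1-{2-methoxy-4-isopropoxy-5-[(trimethylsilyl)ethynyl]phenyl}ethanone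
Conditions: ethynyltrimethylsilane, PdCl2(PPh3)2 (cat.), CuI (cat.), Et3N, THF, 50 °C
Reagents that add atoms: ethynyltrimethylsilane C#C[Si](C)(C)C
Why: Sonogashira coupling of an aryl iodide is reliable even next to an ortho alkoxy group, and the silyl cap prevents alkyne homocoupling.

Step 4
Reactants: 4 1-{2-methoxy-4-isopropoxy-5-[(trimethylsilyl)ethynyl]phenyl}ethanone
Product: 5 1-(5-ethynyl-2-methoxy-4-isopropoxyphenyl)ethanone
Conditions: K2CO3 (cat.), MeOH, rt
Reagents that add atoms: none
Why: Base-catalysed methanolysis of the C(sp)–Si bond should free the terminal alkyne without touching the ethers or the ketone.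

Step 5
Reactants: 5 1-(5-ethynyl-2-methoxy-4-isopropoxyphenyl)ethanone
Product: 7 1-(7-methoxy-2,2-dimethyl-2H-chromen-6-yl)ethanone, via alkenylplatinate oxocarbenium zwitterion 6 (not isolated)
Conditions: PtI4 (10 mol %), anhydrous MeCN, 120 °C, sealed tube
Reagents that add atoms: none
Why: Proposed new method: PtI4 (tetravalent platinum) binds the terminal alkyne and slips towards the terminal carbon, so that positive charge builds on the internal carbon (future C4, stabilised by the para C7 methoxy group); the hydridic tertiary C–H of the isopropyl ether (future C2), held 1,5 to C4 across O1–C8a–C4a, is transferred through a six-membered transition state anti to platinum to give zwitterion 6 (aryl oxocarbenium ion plus a (Z)-alkenylplatinate with the metal cis to the arene), and attack of the platinum-bearing carbon (C3) on the oxocarbenium carbon forms C2–C3 and releases PtI4. The closest known reaction type is the PtI4-catalysed hydride-transfer cycloisomerisation of alkyl-tethered terminal alkynes onto the α-C–H bond of cyclic ethers, together with the Lewis-acid hydride shift/cyclisation of ortho-alkoxybenzylidene malonates to chromans; what is new is the pairing of an aryl isopropyl ether donor with an aryl alkyne acceptor. The pyran ring closes in a 6-endo mode at the oxocarbenium (O1 and C2 both in the ring), and the C3=C4 bond also ends inside the ring. No stereocentre is formed, and the cis ring alkene follows from the anti addition of hydride and platinum. The step needs hydride delivery to C4 to outrun 5-endo attack of O1 on the terminal carbon (benzofuran with loss of propene), five-membered closure through C4 and alkyne hydration: the para methoxy group makes C4, which O1 cannot reach, the electrophilic carbon, the para acetyl group lowers the nucleophilicity of O1, the oxocarbenium ion is tertiary, and the medium is anhydrous. The side chain is carried as the ketone so that no ionisable benzylic C–O bond is exposed to the Lewis acid.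

Step 6
Reactants: 7 1-(7-methoxy-2,2-dimethyl-2H-chromen-6-yl)ethanone
Product: 8 (S)-1-(7-methoxy-2,2-dimethyl-2H-chromen-6-yl)ethanol
Conditions: RuCl2[(R)-xylbinap][(R)-daipen] (0.2 mol %), t-BuOK (2 mol %), H2 (8 atm), i-PrOH, 25 °C
Reagents that add atoms: none
Why: Noyori asymmetric hydrogenation with the (R)-diphosphine/(R)-diamine ruthenium catalyst should deliver hydride to the Re face of the aryl methyl ketone to set the S centre, it reduces C=O in preference to the chromene C=C, and its basic medium keeps the ionisable benzylic alcohol configurationally stable.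

Step 7
Reactants: 9 2-bromo-5-methylphenol
Product: 10 (2-bromo-5-methylphenoxy)triisopropylsilane
Conditions: chlorotriisopropylsilane, imidazole, DMF, rt
Reagents that add atoms: chlorotriisopropylsilane CC(C)[Si](Cl)(C(C)C)C(C)C
Why: Imidazole-promoted silylation gives a bulky aryl silyl ether that should survive Grignard formation and hot carbonate and is later removed by fluoride without acid.

Step 8
Reactants: 10 (2-bromo-5-methylphenoxy)triisopropylsilane; 11 prop-2-yn-1-ol
Product: 15 (Z)-3-iodo-2-[4-methyl-2-(triisopropylsilyloxy)phenyl]prop-2-en-1-ol, via arylmagnesium bromide 12 (not isolated), via bromomagnesium prop-2-yn-1-olate 13 (not isolated), via cyclic alkenylmagnesium alkoxide 14 (not isolated)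
Conditions: 10, Mg, THF, reflux; separately 11, EtMgBr (1.0 equiv), THF, 0 °C; combine, CuI (10 mol %), THF, rt to 45 °C; then iodine, −20 °C to rt; aq. Na2S2O3
Reagents that add atoms: iodine [I][I]
Why: Magnesium insertion gives Grignard 12, whose copper-catalysed, alkoxide-directed anti-carbomagnesiation of 13 puts the aryl group on C2 and magnesium on C3 cis to CH2O in the five-membered chelate 14, and iodinolysis with retention then fixes the Z geometry (iodine cis to CH2OH, trans to the aryl group).

Step 9
Reactants: 15 (Z)-3-iodo-2-[4-methyl-2-(triisopropylsilyloxy)phenyl]prop-2-en-1-ol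
Product: 16 (Z)-tert-butyl({3-iodo-2-[4-methyl-2-(triisopropylsilyloxy)phenyl]prop-2-en-1-yl}oxy)dimethylsilane
Conditions: tert-butylchlorodimethylsilane, imidazole, DMF, 0 °C to rt
Reagents that add atoms: tert-butylchlorodimethylsilane CC(C)(C)[Si](C)(C)Cl
Why: Standard silylation masks the primary alcohol so that only alcohol 8 can act as the oxygen nucleophile in the coupling, and the alkene geometry is not touched.

Step 10
Reactants: 8 (S)-1-(7-methoxy-2,2-dimethyl-2H-chromen-6-yl)ethanol; 16 (Z)-tert-butyl({3-iodo-2-[4-methyl-2-(triisopropylsilyloxy)phenyl]prop-2-en-1-yl}oxy)dimethylsilane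
Product: 17 tert-butyl({(Z)-3-[(S)-1-(7-methoxy-2,2-dimethyl-2H-chromen-6-yl)ethoxy]-2-[4-methyl-2-(triisopropylsilyloxy)phenyl]prop-2-en-1-yl}oxy)dimethylsilane
Conditions: CuI (10 mol %), 3,4,7,8-tetramethyl-1,10-phenanthroline (20 mol %), Cs2CO3, toluene, 80 °C, argon
Reagents that add atoms: none
Why: Ullmann-type copper-catalysed C–O coupling of the caesium alkoxide of 8 with the alkenyl iodide at a monovalent copper/phenanthroline centre should form the O–C(sp2) bond with retention of alkene geometry, and since the C–O bond at the stereocentre is never broken and the medium is basic, the S configuration is kept.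

Step 11
Reactants: 17 tert-butyl({(Z)-3-[(S)-1-(7-methoxy-2,2-dimethyl-2H-chromen-6-yl)ethoxy]-2-[4-methyl-2-(triisopropylsilyloxy)phenyl]prop-2-en-1-yl}oxy)dimethylsilane
Product: 18 2-{(Z)-3-hydroxy-1-[(S)-1-(7-methoxy-2,2-dimethyl-2H-chromen-6-yl)ethoxy]prop-1-en-2-yl}-5-methylphenol (CNP0279099.1)
Conditions: Bu4NF (2.4 equiv), THF, 0 °C to rt; pH 7 buffer work-up; Et3N-deactivated silica
Reagents that add atoms: none
Why: Fluoride-driven desilylation should free both the phenol and the primary alcohol under basic, acid-free conditions that leave the enol ether, the benzylic ether, the stereocentre and the alkene geometry unchanged.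

**Compound list**
1 | 1-(4-hydroxy-2-methoxyphenyl)ethanone | CC(=O)c1ccc(O)cc1OC | starting material
2 | 1-(2-methoxy-4-isopropoxyphenyl)ethanone | CC(=O)c1ccc(OC(C)C)cc1OC | intermediate
3 | 1-(5-iodo-2-methoxy-4-isopropoxyphenyl)ethanone | CC(=O)c1cc(I)c(OC(C)C)cc1OC | intermediate
4 | 1-{2-methoxy-4-isopropoxy-5-[(trimethylsilyl)ethynyl]phenyl}ethanone | CC(=O)c1cc(C#C[Si](C)(C)C)c(OC(C)C)cc1OC | intermediate
5 | 1-(5-ethynyl-2-methoxy-4-isopropoxyphenyl)ethanone | CC(=O)c1cc(C#C)c(OC(C)C)cc1OC | intermediate
6 | alkenylplatinate oxocarbenium zwitterion (Pt cis to the arene) | CC(=O)c1cc(/C=C\[Pt-](I)(I)(I)I)c(cc1OC)[O+]=C(C)C | intermediate (not isolated)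
7 | 1-(7-methoxy-2,2-dimethyl-2H-chromen-6-yl)ethanone | CC(=O)c1cc2C=CC(C)(C)Oc2cc1OC | intermediate
8 | (S)-1-(7-methoxy-2,2-dimethyl-2H-chromen-6-yl)ethanol | COc1cc2c(cc1[C@H](C)O)C=CC(C)(C)O2 | intermediate
9 | 2-bromo-5-methylphenol | Cc1ccc(Br)c(O)c1 | starting material
10 | (2-bromo-5-methylphenoxy)triisopropylsilane | Cc1ccc(Br)c(O[Si](C(C)C)(C(C)C)C(C)C)c1 | intermediate
11 | prop-2-yn-1-ol | C#CCO | starting material
12 | [4-methyl-2-(triisopropylsilyloxy)phenyl]magnesium bromide | Cc1ccc([Mg]Br)c(O[Si](C(C)C)(C(C)C)C(C)C)c1 | intermediate (not isolated)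
13 | bromomagnesium prop-2-yn-1-olate | C#CCO[Mg]Br | intermediate (not isolated)
14 | 4-[4-methyl-2-(triisopropylsilyloxy)phenyl]-2,5-dihydro-1,2-oxamagnesole | Cc1ccc(C2=C[Mg]OC2)c(O[Si](C(C)C)(C(C)C)C(C)C)c1 | intermediate (not isolated)
15 | (Z)-3-iodo-2-[4-methyl-2-(triisopropylsilyloxy)phenyl]prop-2-en-1-ol | I/C=C(\CO)c1ccc(C)cc1O[Si](C(C)C)(C(C)C)C(C)C | intermediate
16 | (Z)-tert-butyl({3-iodo-2-[4-methyl-2-(triisopropylsilyloxy)phenyl]prop-2-en-1-yl}oxy)dimethylsilane | I/C=C(\CO[Si](C)(C)C(C)(C)C)c1ccc(C)cc1O[Si](C(C)C)(C(C)C)C(C)C | intermediate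
17 | tert-butyl({(Z)-3-[(S)-1-(7-methoxy-2,2-dimethyl-2H-chromen-6-yl)ethoxy]-2-[4-methyl-2-(triisopropylsilyloxy)phenyl]prop-2-en-1-yl}oxy)dimethylsilane | COc1cc2c(cc1[C@H](C)O/C=C(\CO[Si](C)(C)C(C)(C)C)c1ccc(C)cc1O[Si](C(C)C)(C(C)C)C(C)C)C=CC(C)(C)O2 | intermediate
18 | 2-{(Z)-3-hydroxy-1-[(S)-1-(7-methoxy-2,2-dimethyl-2H-chromen-6-yl)ethoxy]prop-1-en-2-yl}-5-methylphenol | COc1cc2c(cc1[C@H](C)O/C=C(\CO)c1ccc(C)cc1O)C=CC(C)(C)O2 | target

**Step count**
Total steps: 11. Longest linear sequence: 8 steps (steps 1 to 6, 10 and 11).

**Steps most likely to fail**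

Step 5 (proposed new method). Hydride transfer from the isopropyl methine is slowed by the para acetyl group, and may lose to alkyne hydration, oligomerisation or O-attack with dealkylation. The fallback sets out from 1 and comes back at 7, and closes the ring at O1–C2 by known chemistry. Iodination of 1 with N-iodosuccinimide (ortho to the free phenol, para to the methoxy group) should give 1-(4-hydroxy-5-iodo-2-methoxyphenyl)ethanone F1. A Heck reaction of F1 with 2-methylbut-3-en-2-ol (Pd(OAc)2, P(o-tol)3, Et3N, DMF, 100 °C) should give (E)-1-[4-hydroxy-5-(3-hydroxy-3-methylbut-1-en-1-yl)-2-methoxyphenyl]ethanone F2. Pyridinium tosylate in refluxing toluene should dehydrate F2 to the vinyl ortho-quinone methide, whose oxa-6π electrocyclisation gives 7.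

Step 10. Ligand exchange of the hindered secondary alkoxide at copper may be slow, so that dehydrogenation of 8 to ketone 7 or silyl migration from the phenol at 80 °C competes. The fallback sets out from 16 and comes back at 17. Miyaura borylation of 16 (B2pin2, PdCl2(PPh3)2, PPh3, KOPh, toluene, 50 °C) should give, with retention, (Z)-tert-butyldimethyl({2-[4-methyl-2-(triisopropylsilyloxy)phenyl]-3-(4,4,5,5-tetramethyl-1,3,2-dioxaborolan-2-yl)prop-2-en-1-yl}oxy)silane F3. Oxidative Chan–Lam etherification of 8 with F3 (Cu(OAc)2, Et3N, 4 Å molecular sieves, CH2Cl2, rt, air) should then form the same O–C(sp2) bond at room temperature through a trivalent copper alkoxide/alkenyl intermediate.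

Step 8. The hindered ortho-silyloxyaryl Grignard reagent may add incompletely or with poor regiocontrol to the propargyl alkoxide, or be consumed by protonation. The fallback sets out from 10 and comes back at 15. Miyaura borylation of 10 (B2pin2, PdCl2(dppf), KOAc, dioxane, 80 °C) should give triisopropyl[5-methyl-2-(4,4,5,5-tetramethyl-1,3,2-dioxaborolan-2-yl)phenoxy]silane F4. Rhodium-catalysed syn-hydroarylation of 3-(trimethylsilyl)prop-2-yn-1-ol with F4 ([Rh(cod)OH]2, dioxane/H2O, 80 °C; aryl adds to the carbon remote from silicon) should give (Z)-2-[4-methyl-2-(triisopropylsilyloxy)phenyl]-3-(trimethylsilyl)prop-2-en-1-ol F5, with silicon cis to CH2OH. Iododesilylation of F5 with N-iodosuccinimide (MeCN/ClCH2CN, 0 °C), which goes with retention, should give 15.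

**Further compounds**
F1 | step 5 | 1-(4-hydroxy-5-iodo-2-methoxyphenyl)ethanone | CC(=O)c1cc(I)c(O)cc1OC
F2 | step 5 | (E)-1-[4-hydroxy-5-(3-hydroxy-3-methylbut-1-en-1-yl)-2-methoxyphenyl]ethanone | CC(=O)c1cc(/C=C/C(C)(C)O)c(O)cc1OC
F3 | step 10 | (Z)-tert-butyldimethyl({2-[4-methyl-2-(triisopropylsilyloxy)phenyl]-3-(4,4,5,5-tetramethyl-1,3,2-dioxaborolan-2-yl)prop-2-en-1-yl}oxy)silane | CC1(C)OB(/C=C(\CO[Si](C)(C)C(C)(C)C)c2ccc(C)cc2O[Si](C(C)C)(C(C)C)C(C)C)OC1(C)C
F4 | step 8 | triisopropyl[5-methyl-2-(4,4,5,5-tetramethyl-1,3,2-dioxaborolan-2-yl)phenoxy]silane | Cc1ccc(B2OC(C)(C)C(C)(C)O2)c(O[Si](C(C)C)(C(C)C)C(C)C)c1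
F5 | step 8 | (Z)-2-[4-methyl-2-(triisopropylsilyloxy)phenyl]-3-(trimethylsilyl)prop-2-en-1-ol | C[Si](C)(C)/C=C(\CO)c1ccc(C)cc1O[Si](C(C)C)(C(C)C)C(C)C
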